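**Plan**

- Retrosynthesis: the C3–Br bond is cut first, giving 5,6-dibromo-1H-indole; then the C2–C3 bond of the pyrrole ring is cut.
- The enabling feature is C2: an unsubstituted CH joined only to N1 and C3, so it can derive from the carbon of an aryl isocyanide, with C3 as the ortho-methyl carbon of the same arene.
- The isocyanide goes back through its formamide to 4,5-dibromo-2-methylaniline; cutting the C–Br bond para to nitrogen leads to commercial 5-bromo-2-methylaniline.
- Forward: the benzene ring is bought with one bromine and receives the second; nitrogen is converted to N≡C; the pyrrole ring, the only ring made, closes by base-induced C2–C3 bond formation; C3–Br is added last.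
- Stereochemistry: the target is planar and has no stereogenic element, so nothing has to be set.

Key step: step 4

Assumption: the target has no stereocentre, axis or geometric isomerism, so "single enantiomer" is taken to mean the one achiral structure drawn. The bromines at C4/C5 of the aniline become C5/C6 of the indole.

**Route**

Step 1
Reactants: 1 5-bromo-2-methylaniline; 2 N-bromosuccinimide
Product: 3 4,5-dibromo-2-methylaniline
Conditions: NBS (1.0 equiv), DMF, 0 °C to rt, dark
Reagents that add atoms: N-bromosuccinimide, O=C1CCC(=O)N1Br
Why: Electrophilic aromatic bromination in which the amino group directs NBS to its para carbon C4, whereas the only free ortho carbon C6 is wedged between NH2 and Br, so one equivalent at 0 °C should stop at the 4,5-dibromide.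

Step 2
Reactants: 3 4,5-dibromo-2-methylaniline; 4 formic acid
Product: 5 N-(4,5-dibromo-2-methylphenyl)formamide
Conditions: HCO2H (5 equiv), toluene, reflux, Dean–Stark
Reagents that add atoms: formic acid, OC=O
Why: Thermal N-formylation of the aniline by formic acid (amide condensation), driven to completion by azeotropic removal of water under conditions that leave the aryl bromides untouched.

Step 3
Reactants: 5 N-(4,5-dibromo-2-methylphenyl)formamide
Product: 6 4,5-dibromo-2-methylphenyl isocyanide (1,2-dibromo-4-isocyano-5-methylbenzene)
Conditions: POCl3 (1.1 equiv), Et3N (3 equiv), CH2Cl2, 0 °C
Reagents that add atoms: none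
Why: Standard dehydration of an N-aryl formamide to the isocyanide with POCl3 and a tertiary amine, run cold and basic so that the acid-sensitive N≡C group survives and the methyl group and bromides are not affected.

Step 4
Reactants: 6 4,5-dibromo-2-methylphenyl isocyanide
Product: 10 5,6-dibromo-1H-indole, via (4,5-dibromo-2-isocyanophenyl)methyllithium 7 (not isolated), via 5,6-dibromo-2-lithio-3H-indole 8 (not isolated), via 5,6-dibromo-1-lithioindole 9 (not isolated)
Conditions: LDA (2.1 equiv, commercial alkyllithium-free solution), THF/diglyme, slow addition of 6 at −78 °C, then to rt; H2O quench
Reagents that add atoms: none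
Why: LDA removes a proton from the methyl group, which is acidified by the ortho isocyano group, to give benzylic organolithium 7; its carbanion adds to the divalent isocyanide carbon, forming C2–C3 and the 2-lithio-3H-indole 8, and a base-mediated proton transfer from C3 to C2 (the reason for the second equivalent of amide) gives the aromatic N-lithioindole 9, which water protonates to 10. The closest known reaction type is the Ito–Saegusa indole synthesis of ortho-tolyl isocyanides with lithium amides. The pyrrole ring closes in a 5-endo-dig mode, feasible here because the isocyanide carbon is carbene-like and accepts the nucleophile by α-addition in the plane of the forming ring. No stereocentre is formed. The step needs benzylic deprotonation to win over bromine–lithium exchange, ring metalation next to bromine and amide addition to N≡C; an alkyllithium-free hindered amide at −78 °C and slow addition of 6 to the base should secure this, helped by the fact that ring lithiation is reversible in the presence of diisopropylamine while the cyclization is not. Regiochemistry is not an issue, because 6 has a single methyl group and both bromines already sit on the carbons that become C5 and C6.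

Step 5
Reactants: 10 5,6-dibromo-1H-indole; 2 N-bromosuccinimide
Product: 11 3,5,6-tribromo-1H-indole
Conditions: NBS (1.0 equiv), DMF, 0 °C, dark; cold neutral work-up
Reagents that add atoms: N-bromosuccinimide, O=C1CCC(=O)N1Br
Why: Electrophilic aromatic substitution at C3, the most nucleophilic carbon of the indole, while the dibrominated benzo ring is deactivated, so one equivalent of NBS at 0 °C should stop before C2 reacts.

**Compound list**

1 | 5-bromo-2-methylaniline | Cc1ccc(Br)cc1N | starting material
2 | N-bromosuccinimide | O=C1CCC(=O)N1Br | starting material
3 | 4,5-dibromo-2-methylaniline | Cc1cc(Br)c(Br)cc1N | intermediate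
4 | formic acid | OC=O | starting material
5 | N-(4,5-dibromo-2-methylphenyl)formamide | Cc1cc(Br)c(Br)cc1NC=O | intermediate
6 | 4,5-dibromo-2-methylphenyl isocyanide | Cc1cc(Br)c(Br)cc1[N+]#[C-] | intermediate
7 | (4,5-dibromo-2-isocyanophenyl)methyllithium | [Li]Cc1cc(Br)c(Br)cc1[N+]#[C-] | intermediate
8 | 5,6-dibromo-2-lithio-3H-indole | [Li]C1=Nc2cc(Br)c(Br)cc2C1 | intermediate
9 | 5,6-dibromo-1-lithioindole | [Li]n1ccc2cc(Br)c(Br)cc21 | intermediate
10 | 5,6-dibromo-1H-indole | Brc1cc2[nH]ccc2cc1Br | intermediate
11 | 3,5,6-tribromo-1H-indole | Brc1cc2[nH]cc(Br)c2cc1Br | target

**Step count**

Total steps: 5. Longest linear sequence: 5 steps (1 → 3 → 5 → 6 → 10 → 11).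

**Steps most likely to fail**

Step 4. Ring metalation next to a bromine, followed by halogen migration or loss of lithium bromide to an aryne, could outrun the cyclization. So could intermolecular addition of the benzylic anion or the amide to the isocyanide. The fallback closes the pyrrole ring through N1–C2 instead and needs no carbanion next to the aryl bromides. It sets out from 3. The amino group is oxidised with sodium perborate in acetic acid at about 55 °C to 1,2-dibromo-4-methyl-5-nitrobenzene F1. The methyl group, now activated by the ortho nitro group, is condensed with DMF dimethyl acetal in DMF at about 110 °C to (E)-2-(4,5-dibromo-2-nitrophenyl)-N,N-dimethylethenamine F2. Reduction of the nitro group with iron powder in acetic acid at about 80 °C spares the aryl bromides; the resulting aniline should add to the enamine and lose dimethylamine (Leimgruber–Batcho indole synthesis). The route is rejoined at 10.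

Step 5. Over-bromination at C2 is possible, and the N–H 3-bromoindole may decompose during work-up or chromatography through acid- or light-induced oligomerisation or oxidation at C2. The fallback carries the sensitive position through as an N-silyl derivative. It sets out from 10. Deprotonation with NaH and silylation with TIPSCl in THF at 0 °C should give 5,6-dibromo-1-(triisopropylsilyl)-1H-indole F3. NBS 2 in THF at −78 °C should give 3,5,6-tribromo-1-(triisopropylsilyl)-1H-indole F4; the bulky silyl group shields C2 and the product can be purified and stored. TBAF in THF at 0 °C then releases the free indole under neutral conditions, rejoining the route at 11.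

Step 1. The free aniline may be brominated with poor para selectivity, or a second time at C6, or oxidised by NBS. The fallback changes the directing group before bromination. It sets out from 1, which is formylated with formic acid 4 in refluxing toluene to N-(5-bromo-2-methylphenyl)formamide F5. The formamido group is a weaker and bulkier director than NH2, so NBS 2 in acetic acid at 40–50 °C should brominate only the para position. This gives 5 directly, where the route is rejoined; compound 3 is bypassed.

**Further compounds**

F1 | step 4 | 1,2-dibromo-4-methyl-5-nitrobenzene | Cc1cc(Br)c(Br)cc1[N+](=O)[O-]
F2 | step 4 | (E)-2-(4,5-dibromo-2-nitrophenyl)-N,N-dimethylethenamine | CN(C)/C=C/c1cc(Br)c(Br)cc1[N+](=O)[O-]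
F3 | step 5 | 5,6-dibromo-1-(triisopropylsilyl)-1H-indole | CC(C)[Si](C(C)C)(C(C)C)n1ccc2cc(Br)c(Br)cc21
F4 | step 5 | 3,5,6-tribromo-1-(triisopropylsilyl)-1H-indole | CC(C)[Si](C(C)C)(C(C)C)n1cc(Br)c2cc(Br)c(Br)cc21
F5 | step 1 | N-(5-bromo-2-methylphenyl)formamide | Cc1ccc(Br)cc1NC=O
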